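The oxolane ring is cut into two pieces: O1–C5(CH3)–C4H2, which is (S)-propylene oxide, and C2–C3, which is the triple bond of a propargyl ether. The key step joins them in one flask as a formal (3+2) annulation: the acetylide carbon (future C3) opens the epoxide at C4, then Pd(II) makes the new alkoxide O1 add 5-endo-dig to C2. It exploits the 1,3-relation of O1 and C4 in the ring and leaves a C2=C3 enol ether, so that one hydroboration, steered by the bought C5 centre, sets C2 and C3 together. The dienyl isocoumarin is then grown from C2 by two olefinations, acylation of a chlorinated orsellinate anion, lactonisation and deprotection.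

Key step: step 1

Remark (numbering): ring locants are those of the target oxolane throughout (O1; C2 bears the side chain; C3 the hydroxyl; C4 is CH2; C5 bears the methyl), and C1'–C4' are the diene carbons counted from C2.

Step 1
Reactants: 1 (S)-propylene oxide; 2 tert-butyldimethyl(prop-2-yn-1-yloxy)silane
Product: 4 tert-butyldimethyl{[(5S)-5-methyl-4,5-dihydrofuran-2-yl]methoxy}silane, via alkynol 3 (not isolated)
Conditions: 2, n-BuLi, THF/DMPU, −78 °C; 1 (1.3 equiv), −78 °C → rt; then AcOH (1 equiv), PdCl2(MeCN)2 (5 mol %), rt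
Reagents that add atoms: none
Why: The lithium acetylide of 2 opens the epoxide by SN2 attack at the unhindered C4 methylene (C3–C4 bond), which leaves the C5 centre untouched and places the new alkoxide oxygen in reach of the internal alkyne carbon. After neutralisation, Pd(II) π-activates the triple bond and O1 adds anti across it in a 5-endo-dig closure (O1–C2 bond); protonolysis of the vinyl–palladium bond at C3 releases the enol ether and the catalyst. The closest known reaction types are the acetylide opening of terminal epoxides and the Pd(II)-catalysed cycloisomerisation of 3-alkyn-1-ols to 2,3-dihydrofurans, which together amount to a formal (3+2) annulation of an epoxide with an alkyne. No new stereocentre is formed: C5 is bought with 1, and the C2=C3 bond made here is what allows C2 and C3 to be set together in step 2. The step needs attack at CH2 rather than CH (secured by sterics in an SN2 process) and endo rather than 4-exo-dig closure (the latter would give a strained 2-alkylideneoxetane), and the acetate buffer should keep the acid-labile enol ether from hydrolysis or double-bond migration.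

Step 2
Reactants: 4 tert-butyldimethyl{[(5S)-5-methyl-4,5-dihydrofuran-2-yl]methoxy}silane
Product: 5 (2R,3S,5S)-2-{[(tert-butyldimethylsilyl)oxy]methyl}-5-methyloxolan-3-ol
Conditions: BH3·THF, THF, −20 → 0 °C; then NaOH, H2O2, 0 °C
Reagents that add atoms: hydrogen peroxide, OO
Why: Brown hydroboration–oxidation of the enol ether should put boron on C3 and hydrogen on C2 in a syn addition from the ring face anti to the C5 methyl, so that after oxidation with retention the C3 hydroxyl is trans to both the C2 substituent and the methyl group while the C2 and C5 substituents are cis.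

Step 3
Reactants: 5 (2R,3S,5S)-2-{[(tert-butyldimethylsilyl)oxy]methyl}-5-methyloxolan-3-ol
Product: 6 (2R,3S,5S)-2-(hydroxymethyl)-5-methyloxolan-3-ol
Conditions: CSA (cat.), MeOH, 0 °C → rt
Reagents that add atoms: none
Why: Acid-catalysed methanolysis of a primary silyl ether, which touches no stereocentre and gives only a volatile by-product.

Step 4
Reactants: 6 (2R,3S,5S)-2-(hydroxymethyl)-5-methyloxolan-3-ol
Product: 8 (2E)-3-[(2R,3S,5S)-3-hydroxy-5-methyloxolan-2-yl]prop-2-enal, via hydroxy aldehyde 7 (not isolated)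
Conditions: TEMPO (10 mol %), PhI(OAc)2, CH2Cl2, rt; then Ph3P=CHCHO (1.1 equiv), rt → 40 °C
Reagents that add atoms: (triphenylphosphoranylidene)acetaldehyde, O=CC=P(c1ccccc1)(c1ccccc1)c1ccccc1
Why: The oxoammonium (TEMPO) oxidation should select the primary over the hindered secondary alcohol, and the stabilised ylide should trap the saturated aldehyde in an E-selective Wittig reaction before the α-alkoxy centre C2 can epimerise.

Step 5
Reactants: 8 (2E)-3-[(2R,3S,5S)-3-hydroxy-5-methyloxolan-2-yl]prop-2-enal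
Product: 9 (2E,4E)-5-[(2R,3S,5S)-3-hydroxy-5-methyloxolan-2-yl]-N-methoxy-N-methylpenta-2,4-dienamide
Conditions: (EtO)2P(O)CH2C(O)N(OMe)Me, LiCl, DBU, MeCN, 0 °C → rt
Reagents that add atoms: diethyl {2-[methoxy(methyl)amino]-2-oxoethyl}phosphonate, CCOP(=O)(CC(=O)N(C)OC)OCC
Why: Horner–Wadsworth–Emmons olefination under Masamune–Roush conditions, which tolerate the free hydroxyl and should give the new (E)-alkene from a stabilised phosphonate.

Step 6
Reactants: 10 methyl 2,4-dihydroxy-6-methylbenzoate (methyl orsellinate)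
Product: 11 methyl 3-chloro-4,6-dihydroxy-2-methylbenzoate
Conditions: SO2Cl2 (1.0 equiv), Et2O, 0 °C → rt
Reagents that add atoms: sulfuryl chloride, O=S(=O)(Cl)Cl
Why: Electrophilic aromatic chlorination is expected at the position para to the ester-chelated hydroxyl and ortho to the free one (next to the methyl group), with one equivalent of reagent limiting the isomeric and dichloro by-products.

Step 7
Reactants: 11 methyl 3-chloro-4,6-dihydroxy-2-methylbenzoate
Product: 12 methyl 3-chloro-4,6-bis(methoxymethoxy)-2-methylbenzoate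
Conditions: NaH, MOMCl, DMF, 0 °C → rt
Reagents that add atoms: chloromethyl methyl ether, COCCl
Why: Williamson-type O-alkylation of both phenoxides gives acetals that withstand the lateral lithiation of step 8.

Step 8
Reactants: 12 methyl 3-chloro-4,6-bis(methoxymethoxy)-2-methylbenzoate; 9 (2E,4E)-5-[(2R,3S,5S)-3-hydroxy-5-methyloxolan-2-yl]-N-methoxy-N-methylpenta-2,4-dienamide
Product: 14 5-chloro-3-[(1E,3E)-4-[(2R,3S,5S)-3-hydroxy-5-methyloxolan-2-yl]buta-1,3-dien-1-yl]-6,8-bis(methoxymethoxy)-1H-isochromen-1-one, via keto ester 13 (not isolated)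
Conditions: 12 (2.5 equiv), LDA (2.5 equiv), THF, −78 °C; 9 (1 equiv); AcOH, −78 °C; then DBU, 40 °C
Reagents that add atoms: none
Why: Lateral lithiation of the ortho-toluate gives a benzylic anion that should add 1,2 to the Weinreb amide (Weinreb ketone synthesis; one equivalent is spent on the free hydroxyl), and after the quench DBU enolises the benzylic ketone, whose enol oxygen acylates on the neighbouring methyl ester (6-exo-trig enol lactonisation) to form the isocoumarin.

Step 9
Reactants: 14 5-chloro-3-[(1E,3E)-4-[(2R,3S,5S)-3-hydroxy-5-methyloxolan-2-yl]buta-1,3-dien-1-yl]-6,8-bis(methoxymethoxy)-1H-isochromen-1-one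
Product: 15 5-chloro-6,8-dihydroxy-3-[(1E,3E)-4-[(2R,3S,5S)-3-hydroxy-5-methyloxolan-2-yl]buta-1,3-dien-1-yl]-1H-isochromen-1-one (CNP0086741.1)
Conditions: HCl (0.5 M), MeOH/THF, 0 °C → rt
Reagents that add atoms: none
Why: Acid-catalysed acetal exchange of the two aryl MOM ethers with methanol, run dilute and cold to spare the dienylic C2–O1 ether.

Compound list
1 | (S)-propylene oxide [(2S)-2-methyloxirane] | C[C@H]1CO1 | starting material
2 | tert-butyldimethyl(prop-2-yn-1-yloxy)silane | C#CCO[Si](C)(C)C(C)(C)C | starting material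
3 | (2S)-6-[(tert-butyldimethylsilyl)oxy]hex-4-yn-2-ol | C[C@H](O)CC#CCO[Si](C)(C)C(C)(C)C | intermediate
4 | tert-butyldimethyl{[(5S)-5-methyl-4,5-dihydrofuran-2-yl]methoxy}silane | C[C@H]1CC=C(CO[Si](C)(C)C(C)(C)C)O1 | intermediate
5 | (2R,3S,5S)-2-{[(tert-butyldimethylsilyl)oxy]methyl}-5-methyloxolan-3-ol | C[C@H]1C[C@H](O)[C@@H](CO[Si](C)(C)C(C)(C)C)O1 | intermediate
6 | (2R,3S,5S)-2-(hydroxymethyl)-5-methyloxolan-3-ol | C[C@H]1C[C@H](O)[C@@H](CO)O1 | intermediate
7 | (2S,3S,5S)-3-hydroxy-5-methyloxolane-2-carbaldehyde | C[C@H]1C[C@H](O)[C@@H](C=O)O1 | intermediate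
8 | (2E)-3-[(2R,3S,5S)-3-hydroxy-5-methyloxolan-2-yl]prop-2-enal | C[C@H]1C[C@H](O)[C@@H](/C=C/C=O)O1 | intermediate
9 | (2E,4E)-5-[(2R,3S,5S)-3-hydroxy-5-methyloxolan-2-yl]-N-methoxy-N-methylpenta-2,4-dienamide | C[C@H]1C[C@H](O)[C@@H](/C=C/C=C/C(=O)N(C)OC)O1 | intermediate
10 | methyl 2,4-dihydroxy-6-methylbenzoate | COC(=O)c1c(C)cc(O)cc1O | starting material
11 | methyl 3-chloro-4,6-dihydroxy-2-methylbenzoate | COC(=O)c1c(C)c(Cl)c(O)cc1O | intermediate
12 | methyl 3-chloro-4,6-bis(methoxymethoxy)-2-methylbenzoate | COC(=O)c1c(C)c(Cl)c(OCOC)cc1OCOC | intermediate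
13 | methyl 3-chloro-2-[(3E,5E)-6-[(2R,3S,5S)-3-hydroxy-5-methyloxolan-2-yl]-2-oxohexa-3,5-dien-1-yl]-4,6-bis(methoxymethoxy)benzoate | C[C@H]1C[C@H](O)[C@@H](/C=C/C=C/C(=O)Cc2c(Cl)c(OCOC)cc(OCOC)c2C(=O)OC)O1 | intermediate
14 | 5-chloro-3-[(1E,3E)-4-[(2R,3S,5S)-3-hydroxy-5-methyloxolan-2-yl]buta-1,3-dien-1-yl]-6,8-bis(methoxymethoxy)-1H-isochromen-1-one | C[C@H]1C[C@H](O)[C@@H](/C=C/C=C/c2cc3c(Cl)c(OCOC)cc(OCOC)c3c(=O)o2)O1 | intermediate
15 | 5-chloro-6,8-dihydroxy-3-[(1E,3E)-4-[(2R,3S,5S)-3-hydroxy-5-methyloxolan-2-yl]buta-1,3-dien-1-yl]-1H-isochromen-1-one | C[C@H]1C[C@H](O)[C@@H](/C=C/C=C/c2cc3c(Cl)c(O)cc(O)c3c(=O)o2)O1 | target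

Total step count: 9. Longest linear sequence: 7 steps (steps 1–5, 8 and 9).

Steps most likely to fail

Step 1. The acid-labile enol ether may be lost by hydrolysis or double-bond migration during the Pd(II) stage, and the epoxide opening may be slow without a Lewis acid. The fallback sets out from 1 and comes back at 4. The epoxide 1 is opened with lithium acetylide–ethylenediamine complex in DMSO to (2S)-pent-4-yn-2-ol F1. This terminal alkynol is cycloisomerised through a tungsten vinylidene (W(CO)6 cat., Et3N, THF, hν) to (2S)-2-methyl-2,3-dihydrofuran F2. The enol ether CH next to oxygen is lithiated (t-BuLi, THF, −78 → 0 °C) and the anion trapped with paraformaldehyde to give [(5S)-5-methyl-4,5-dihydrofuran-2-yl]methanol F3, which is silylated (TBSCl, imidazole, DMF) to 4.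

Step 2. Facial selectivity may be poor, because a methyl group at C5 is a weak steering element for borane. The fallback sets out from 3 and comes back at 6. Alkynol 3 is isolated by aqueous work-up before any palladium is added and hydrogenated over Lindlar catalyst (quinoline) to (2S,4Z)-6-[(tert-butyldimethylsilyl)oxy]hex-4-en-2-ol F4. The silyl group is removed (CSA, MeOH) to give (2Z,5S)-hex-2-ene-1,5-diol F5. A reagent-controlled Sharpless epoxidation (Ti(OiPr)4, D-(−)-diethyl tartrate, t-BuOOH, 4 Å sieves, CH2Cl2, −20 °C) then gives the cis-epoxy diol [(2R,3S)-3-[(2S)-2-hydroxypropyl]oxiran-2-yl]methanol F6. On treatment with t-BuOK in t-BuOH/THF, a Payne rearrangement moves the epoxide to C2–C1' and the C5 alkoxide opens it 5-exo at C2. The two inversions at C2 leave the C3 hydroxyl trans to the C2 substituent and should give diol 6.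

Step 8. The soft benzylic anion may add in a conjugate (1,4 or 1,6) sense to the dienamide or condense with itself. The fallback sets out from 8 and comes back at 15. The lithium enolate of N-methoxy-N-methylacetamide (LDA, THF, −78 °C) is added to enal 8 to give (4E)-3-hydroxy-5-[(2R,3S,5S)-3-hydroxy-5-methyloxolan-2-yl]-N-methoxy-N-methylpent-4-enamide F7, used as both carbinol epimers. Both hydroxyls are silylated (TBSOTf, 2,6-lutidine) to the bis-silyl ether F8. Lithiated 12 is acylated with this saturated amide, where only 1,2-addition is possible, to give the β-silyloxy benzylic ketone F9. DBU then eliminates silanolate (E1cB) to the dienone and closes the enol lactone, giving the 3-O-silyl ether of 14, F10. The acid of step 9 removes the silyl group together with the MOM groups to give 15.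

Further compounds
F1 | step 1 | (2S)-pent-4-yn-2-ol | C[C@H](O)CC#C
F2 | step 1 | (2S)-2-methyl-2,3-dihydrofuran | C[C@H]1CC=CO1
F3 | step 1 | [(5S)-5-methyl-4,5-dihydrofuran-2-yl]methanol | C[C@H]1CC=C(CO)O1
F4 | step 2 | (2S,4Z)-6-[(tert-butyldimethylsilyl)oxy]hex-4-en-2-ol | C[C@H](O)C/C=C\CO[Si](C)(C)C(C)(C)C
F5 | step 2 | (2Z,5S)-hex-2-ene-1,5-diol | C[C@H](O)C/C=C\CO
F6 | step 2 | [(2R,3S)-3-[(2S)-2-hydroxypropyl]oxiran-2-yl]methanol | C[C@H](O)C[C@@H]1O[C@@H]1CO
F7 | step 8 | (4E)-3-hydroxy-5-[(2R,3S,5S)-3-hydroxy-5-methyloxolan-2-yl]-N-methoxy-N-methylpent-4-enamide (both C3 epimers) | C[C@H]1C[C@H](O)[C@@H](/C=C/C(O)CC(=O)N(C)OC)O1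
F8 | step 8 | (4E)-3-[(tert-butyldimethylsilyl)oxy]-5-[(2R,3S,5S)-3-[(tert-butyldimethylsilyl)oxy]-5-methyloxolan-2-yl]-N-methoxy-N-methylpent-4-enamide | C[C@H]1C[C@H](O[Si](C)(C)C(C)(C)C)[C@@H](/C=C/C(O[Si](C)(C)C(C)(C)C)CC(=O)N(C)OC)O1
F9 | step 8 | methyl 2-[(5E)-4-[(tert-butyldimethylsilyl)oxy]-6-[(2R,3S,5S)-3-[(tert-butyldimethylsilyl)oxy]-5-methyloxolan-2-yl]-2-oxohex-5-en-1-yl]-3-chloro-4,6-bis(methoxymethoxy)benzoate | C[C@H]1C[C@H](O[Si](C)(C)C(C)(C)C)[C@@H](/C=C/C(O[Si](C)(C)C(C)(C)C)CC(=O)Cc2c(Cl)c(OCOC)cc(OCOC)c2C(=O)OC)O1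
F10 | step 8 | 3-[(1E,3E)-4-[(2R,3S,5S)-3-[(tert-butyldimethylsilyl)oxy]-5-methyloxolan-2-yl]buta-1,3-dien-1-yl]-5-chloro-6,8-bis(methoxymethoxy)-1H-isochromen-1-one | C[C@H]1C[C@H](O[Si](C)(C)C(C)(C)C)[C@@H](/C=C/C=C/c2cc3c(Cl)c(OCOC)cc(OCOC)c3c(=O)o2)O1
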